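**Plan**
- The target is an achiral 2,5-dihydroxy-1,4-benzoquinone with a methyl group on C3 and an unbranched C21 chain on C6; there is no stereocentre, so no stereocontrol is needed.
- Retrosynthesis: (i) the dihydroxyquinone ring is unmasked from a 1,2,4,5-tetramethoxybenzene ring (hydrolysis of two vinylogous esters, then oxidative demethylation); (ii) the chain is cut between C3' and C4' (counted from the ring) into a 3-arylpropyl and an octadecyl radical, each released from a carboxylic acid as its N-acyloxyphthalimide; (iii) the ring–C1' and ring–CH3 bonds are cut back to aryllithiums of 1,2,4,5-tetramethoxybenzene.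
- Enabling feature: C3' and C4' are unsubstituted CH2 groups of a saturated polymethylene chain, so both halves are plain primary radicals available by decarboxylation and the union leaves no functional group behind. The only redox-active part, the quinone ring, travels as the tetramethoxybenzene ring, which is inert at the cathode where the coupling takes place.
- Forward: methylation and alkylation of the ring (steps 1–2), activation of both acids (steps 3–4), nickel-electrocatalytic doubly decarboxylative coupling (step 5), then oxidation to the quinone and hydrolysis (steps 6–7).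

Key step: step 5

Remark: 1,2,4,5-tetramethoxybenzene (1), trimethyl 4-bromoorthobutyrate (3) and nonadecanoic acid (8) are taken as purchasable.

**Step 1**
Reactants: 1 1,2,4,5-tetramethoxybenzene
Product: 2 1,2,4,5-tetramethoxy-3-methylbenzene (2,3,5,6-tetramethoxytoluene)
Conditions: n-BuLi (1.05 equiv), THF, 0 °C to rt; MeI, 0 °C to rt
Reagents that add atoms: iodomethane, CI
Why: Directed ortho-metalation: each ring C–H of 1 lies between two methoxy groups and should be lithiated cleanly, and the aryllithium is methylated by SN2 on iodomethane.

**Step 2**
Reactants: 2 2,3,5,6-tetramethoxytoluene; 3 trimethyl 4-bromoorthobutyrate (4-bromo-1,1,1-trimethoxybutane)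
Product: 6 4-(2,3,5,6-tetramethoxy-4-methylphenyl)butanoic acid, via ortho ester 4 (not isolated), via methyl ester 5 (not isolated)
Conditions: n-BuLi, THF, 0 °C; 3, DMPU, −78 °C to rt; 1 M HCl, THF, rt; LiOH, THF–MeOH–H2O, 50 °C; then HCl (aq), acid–base extraction
Reagents that add atoms: water, O; lithium hydroxide, [Li+].[OH-]
Why: Directed ortho-metalation of the last ring C–H (again between two methoxy groups) and SN2 alkylation of the aryllithium by the primary bromide, whose acid carbon is masked as an ortho ester that can neither enolise nor be attacked; acidic work-up should unmask the methyl ester and saponification then gives the acid.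

**Step 3**
Reactants: 6 4-(2,3,5,6-tetramethoxy-4-methylphenyl)butanoic acid
Product: 7 1,3-dioxoisoindolin-2-yl 4-(2,3,5,6-tetramethoxy-4-methylphenyl)butanoate
Conditions: N-hydroxyphthalimide, DIC, DMAP (cat.), CH2Cl2, rt
Reagents that add atoms: N-hydroxyphthalimide, O=C1c2ccccc2C(=O)N1O
Why: Carbodiimide (Steglich-type) esterification of an unhindered primary acid with N-hydroxyphthalimide should give the redox-active ester, with no other reactive group in the molecule.

**Step 4**
Reactants: 8 nonadecanoic acid
Product: 9 1,3-dioxoisoindolin-2-yl nonadecanoate
Conditions: N-hydroxyphthalimide, DIC, DMAP (cat.), CH2Cl2, rt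
Reagents that add atoms: N-hydroxyphthalimide, O=C1c2ccccc2C(=O)N1O
Why: The same carbodiimide (Steglich-type) esterification, applied to a plain fatty acid.

**Step 5**
Reactants: 7 1,3-dioxoisoindolin-2-yl 4-(2,3,5,6-tetramethoxy-4-methylphenyl)butanoate; 9 1,3-dioxoisoindolin-2-yl nonadecanoate (3 equiv)
Product: 10 1-henicosyl-2,3,5,6-tetramethoxy-4-methylbenzene
Conditions: NiCl2·6H2O (20 mol%), 2,2':6',2''-terpyridine (20 mol%), AgNO3 (0.3 equiv), NMP, Mg(+)/RVC(−), constant current, rt
Reagents that add atoms: none
Why: Cathodically generated low-valent Ni(terpyridine) passes one electron to each N-acyloxyphthalimide, which fragments to CO2, phthalimide anion and a primary alkyl radical (octadecyl from 9, 3-arylpropyl from 7); the nickel centre captures the two radicals in turn and the dialkylnickel(III) species forms the CH2–CH2 bond by reductive elimination, the Mg anode supplying the two electrons. The closest known reaction type is the nickel-electrocatalytic doubly decarboxylative C(sp3)–C(sp3) coupling of two redox-active esters on a silver-nanoparticle-coated cathode, a reductive counterpart of the mixed Kolbe electrolysis that is established for pairs of unbranched primary acids. No ring is closed and no stereocentre is formed. The step needs cross- over homo-coupling, which rests on the threefold excess of the lipid ester 9; its homodimer hexatriacontane is a hydrocarbon and should separate easily from the tetraether 10. The step also needs the arene to stay intact: the reductive manifold leaves the very electron-rich tetramethoxybenzene ring untouched (an anodic Kolbe coupling would oxidise it first), and both ortho positions are blocked by methoxy groups, which disfavours cyclisation of the 3-arylpropyl radical onto the ring.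

**Step 6**
Reactants: 10 1-henicosyl-2,3,5,6-tetramethoxy-4-methylbenzene
Product: 11 3-henicosyl-2,5-dimethoxy-6-methyl-1,4-benzoquinone
Conditions: CAN (2.5 equiv), MeCN–CH2Cl2–H2O, 0 °C
Reagents that add atoms: water, O
Why: Oxidative demethylation of a p-dimethoxyarene by cerium(IV): the arene radical cation is attacked by water and loses two para methyl groups as methanol; either para pair gives the same p-quinone, and any o-quinone isomer would converge on the same product in step 7.

**Step 7**
Reactants: 11 3-henicosyl-2,5-dimethoxy-6-methyl-1,4-benzoquinone
Product: 12 2,5-dihydroxy-3-henicosyl-6-methyl-1,4-benzoquinone (target)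
Conditions: NaOH (2 M aq), EtOH–THF, 60 °C; then HCl (aq)
Reagents that add atoms: sodium hydroxide, [Na+].[OH-]
Why: Both methoxy groups are vinylogous esters and should be replaced by hydroxide through conjugate addition–elimination (vinylogous ester saponification); the bis-enolate is stable to base and acidification gives the dihydroxyquinone.

**Compound list**
1 | 1,2,4,5-tetramethoxybenzene | COc1cc(OC)c(OC)cc1OC | starting material
2 | 1,2,4,5-tetramethoxy-3-methylbenzene (2,3,5,6-tetramethoxytoluene) | Cc1c(OC)c(OC)cc(OC)c1OC | intermediate
3 | trimethyl 4-bromoorthobutyrate (4-bromo-1,1,1-trimethoxybutane) | COC(CCCBr)(OC)OC | starting material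
4 | 1,2,4,5-tetramethoxy-3-methyl-6-(4,4,4-trimethoxybutyl)benzene (ortho ester, not isolated) | COc1c(C)c(OC)c(OC)c(CCCC(OC)(OC)OC)c1OC | intermediate
5 | methyl 4-(2,3,5,6-tetramethoxy-4-methylphenyl)butanoate (not isolated) | COC(=O)CCCc1c(OC)c(OC)c(C)c(OC)c1OC | intermediate
6 | 4-(2,3,5,6-tetramethoxy-4-methylphenyl)butanoic acid | OC(=O)CCCc1c(OC)c(OC)c(C)c(OC)c1OC | intermediate
7 | 1,3-dioxoisoindolin-2-yl 4-(2,3,5,6-tetramethoxy-4-methylphenyl)butanoate | O=C(CCCc1c(OC)c(OC)c(C)c(OC)c1OC)ON1C(=O)c2ccccc2C1=O | intermediate
8 | nonadecanoic acid | CCCCCCCCCCCCCCCCCCC(=O)O | starting material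
9 | 1,3-dioxoisoindolin-2-yl nonadecanoate | CCCCCCCCCCCCCCCCCCC(=O)ON1C(=O)c2ccccc2C1=O | intermediate
10 | 1-henicosyl-2,3,5,6-tetramethoxy-4-methylbenzene | CCCCCCCCCCCCCCCCCCCCCc1c(OC)c(OC)c(C)c(OC)c1OC | intermediate
11 | 3-henicosyl-2,5-dimethoxy-6-methyl-1,4-benzoquinone | CCCCCCCCCCCCCCCCCCCCCC1=C(OC)C(=O)C(C)=C(OC)C1=O | intermediate
12 | 2,5-dihydroxy-3-henicosyl-6-methyl-1,4-benzoquinone | CCCCCCCCCCCCCCCCCCCCCC1=C(O)C(=O)C(C)=C(O)C1=O | target

**Step count:** 7 steps in total. The longest linear sequence is 6 steps (1, 2, 3, 5, 6, 7 from compound 1); step 4 is a one-step side branch.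

**Steps most likely to fail**

Step 5. The two primary radicals may pair statistically, so that homo-coupling of each partner and simple reduction of the radicals to the alkanes lower the share of cross-product. The fallback replaces the radical union by a two-electron cross-coupling at the same bond and sets out from compound 2. Lithiation of 2 (n-BuLi, THF) and reaction with allyl bromide should give 1-allyl-2,3,5,6-tetramethoxy-4-methylbenzene F1. Anti-Markovnikov hydroboration with 9-BBN should give B-[3-(2,3,5,6-tetramethoxy-4-methylphenyl)propyl]-9-borabicyclo[3.3.1]nonane F2. A B-alkyl Suzuki–Miyaura coupling of F2 with 1-bromooctadecane (Pd(OAc)2, PCy3, K3PO4·H2O, THF, rt) would then form the same CH2–CH2 bond and return to the route at compound 10.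

Step 2. The aryllithium is flanked by two methoxy groups and may alkylate slowly, so that E2 elimination of the bromide or proton quench takes over. The fallback changes from alkylation to acylation followed by deoxygenation and sets out from compound 2. The aryllithium of 2 is added to succinic anhydride at −78 °C to give 4-oxo-4-(2,3,5,6-tetramethoxy-4-methylphenyl)butanoic acid F3. Ionic hydrogenation of the aryl ketone (Et3SiH, TFA) removes the carbonyl oxygen and returns to the route at compound 6.

Step 6. Oxidation by cerium(IV) may not stop cleanly at the p-quinone: over-oxidation, attack at the benzylic positions and poor mixing of the lipophilic substrate with the aqueous oxidant are possible. The fallback avoids a metal oxidant and sets out from compound 10. Exhaustive ether cleavage with BBr3 (CH2Cl2, −78 °C to rt) should give 3-henicosyl-6-methylbenzene-1,2,4,5-tetrol F4. This tetrol is expected to autoxidise in air (O2, aqueous NaHCO3–THF, then acid) directly to the dihydroxyquinone, so the fallback comes back at the target 12 and bypasses compound 11 and step 7.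

**Further compounds**
F1 | step 5 | 1-allyl-2,3,5,6-tetramethoxy-4-methylbenzene | C=CCc1c(OC)c(OC)c(C)c(OC)c1OC
F2 | step 5 | B-[3-(2,3,5,6-tetramethoxy-4-methylphenyl)propyl]-9-borabicyclo[3.3.1]nonane | COc1c(C)c(OC)c(OC)c(CCCB2C3CCCC2CCC3)c1OC
F3 | step 2 | 4-oxo-4-(2,3,5,6-tetramethoxy-4-methylphenyl)butanoic acid | OC(=O)CCC(=O)c1c(OC)c(OC)c(C)c(OC)c1OC
F4 | step 6 | 3-henicosyl-6-methylbenzene-1,2,4,5-tetrol | CCCCCCCCCCCCCCCCCCCCCc1c(O)c(O)c(C)c(O)c1O
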